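The earlier runs and the new flask are simulated for substances that don't exist, and the scatter is random.

These flasks are slow: Monday's J still stands at 39% after 8.00 h. The ledger can do without a clock, though, if J leaves by two exits: the ratio of their rates then carries the books.

| setting | Monday's | Thursday's | maple | oak | birch | alder | cedar |
|---|---|---|---|---|---|---|---|
| J | 0.020 M | 0.020 M | 0.020 M | 0.060 M | 0.15 M | 0.50 M | 1.5 M |
| Z | 0.79 M | 1.1 M | 0.525 M | 0.525 M | 0.525 M | 0.525 M | 0.525 M |
| remark | run made earlier | run made earlier |  |  |  |  |  |
| time |  |  | 3.0 d | 3.0 d | 3.0 d | 3.0 d | 3.0 d |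

| run | time / h | X / % | J / % |
|---|---|---|---|
| Monday's | 3.00 | 25 | 73 |
| Monday's | 8.00 | 54 | 39 |
| Monday's | 15.0 | 69 | 17 |
| Monday's | 25.0 | 81 | 5 |
| Monday's | 30.0 | 86 | 7 |
| Monday's | 40.0 | 84 | 2 |
| Thursday's | 3.00 | 32 | 64 |
| Thursday's | 8.00 | 64 | 26 |
| Thursday's | 15.0 | 79 | 8 |
| Thursday's | 25.0 | 88 | 4 |
| Thursday's | 30.0 | 85 | 0 |
| Thursday's | 40.0 | 88 | 0 |

(readings scatter by 1.5 percentage points)

- the numbers in the tables scatter with a standard deviation of 1.5 percentage points
- a step back or a flat step of under half a percent of the largest counts as no turn
- a reading or a percentage of X counts all its forms, free or not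
- the concentration of X that is asked is that of its free form alone
- "hardly changes" means that all values lie within two and a half points (for a concentration: within two and a half percent of the largest)
- a step back or a flat step of under half a percent of the largest counts as no turn

1. [X] (only what is free in solution) at the end for maple, oak, birch, alder, cedar, in this order
2. the course of these numbers from the first flask to the last (falls, then rises / falls all the way / rises, then falls / rises all the way / hardly changes)

Dividing the rate into X by the rate of the other loss removes time. Each run's last readings give X over the J missing from the balance, and that ratio reads higher on Thursday, at the higher Z. Divided by Z, it reads 7.59 M⁻¹ on Monday and 6.67 M⁻¹ on Thursday, both with the scatter of the readings. Their mean, 7.13 M⁻¹, is the split constant, a selectivity factor: X made per J otherwise lost, per unit of Z.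

My own ledger for maple, where J is the limiting reagent:

J charged: 0.020 M
share into X = g·Z / (1 + g·Z) = 78.9%
into X: 0.01578 M
lost otherwise: 0.004220 M

Scaling Monday's loss of J to maple's Z gives a half-life of 8.23 h, shorter than the 3.0 d allowed, so maple's books should close.

With larger charges of J, Z falls along the way, so my share is taken at a mean Z, the charge less half the Z reckoned into X:

oak: 0.0469 M
birch, share 76.9%: 0.115 M
alder: 0.350 M

Cedar charges more J than Z, so Z is the limiting reagent there and caps X at 0.525 M. This ledger counts X in all its forms. Thursday's last reading holds 0.0176 M of X, so the runs test no level above that.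

The forecast gives 0.0157 M, 0.047 M, 0.115 M, 0.345 M and 0.52 M, with the course rises all the way. It sits below my alder figure and below my cedar cap. Its caution reads: “The runs show no evidence of binding, but they cannot exclude it.”

The flasks give 0.0158 M, 0.0471 M, 0.115 M, 0.150 M and 0.150 M of free X, with the course rises all the way.

    J + Z → X (k = 3.60 × 10⁻⁵ M⁻¹ s⁻¹)
    J → L (k = 4.60 × 10⁻⁶ s⁻¹)
    Z → Q (k = 9.90 × 10⁻⁷ s⁻¹)
    D ⇌ X, rate k4*(cs4 - [X]) while solid is left; crystals form when [X] > cs4 (solubility = 0.150 M, k = 7.40 × 10⁻⁴ s⁻¹)

The split constant carries over: its ledger share of 78.9% for maple stands beside 79.1% of X at the end, and its ledger share of 76.9% for birch beside 76.9%. Cedar parts from the forecast, and the largest single effect on its free X is the solubility limit of X. With that limit removed, cedar's free X reaches 0.510 M, against 0.150 M with it. The difference lies as crystals of D, which hold 24.0% of the J charged, counted within the 34.0% of X.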